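**Strategy.** The oxonane is not closed directly. Its C2–C3 bond (numbering below), between the tetrahydrofuran ether methine C2 and the oxygenated carbon C3, is made as the ring-closing bond of a small 2,6-cis-oxane. A SmI2 ketyl–olefin cyclisation joins an aldehyde carbon (C3) to the β-carbon of a β-alkoxyacrylate (C2); the precursor is an acyclic aldehyde–acrylate, and C2 is set by a sacrificial allylic centre, C6. A copper-catalysed oxonium-ylide [2,3]-shift later moves O1 from C6 to C9 and expands this oxane by three atoms into the Z-oxonene/tetrahydrofuran bicycle. Diels–Alder annulation of ring A, double methyl addition and lactonisation complete the target.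

Key step: step 5

Numbering used (eunicellane): C1 and C10 are the ring-fusion CH of the cyclohexane (ring A); C2 and C9 are the CH–O of the tetrahydrofuran and O1 is its oxygen; C3 is the quaternary C(CH3)(O3) of the lactone (methyl C18); C4, C5 are CH2; C6=C7 is the Z-olefin (methyl C19 on C7); C8 is CH2; C11 is C(CH3)(OAc) (methyl C20); C12, C13 are CH2; C14 carries C15H(C17H3)–C16(=O)–O3. Target: 1S,2S,3S,9S,10R,11R,14R,15R, 6Z.

Remark: the C3 carbinol centre formed in step 5 is provisional; it is oxidised in step 17 and set for good in step 18.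

Step 1
Reactants: 1 4,4-dimethoxybutanenitrile; 2 isopropenylmagnesium bromide
Product: 4 6,6-dimethoxy-2-methylhex-1-en-3-one, via bromomagnesium ketimine 3 (not isolated)
Conditions: THF, 0 °C to rt; then aq. HCl/NH4Cl (pH 4), 0 °C
Reagents that add atoms: water, O
Why: Grignard addition to a nitrile stops at the magnesium ketimine, which is hydrolysed at pH 4 to the isopropenyl ketone while the dimethyl acetal should survive.

Step 2
Reactants: 4 6,6-dimethoxy-2-methylhex-1-en-3-one
Product: 5 (3S)-6,6-dimethoxy-2-methylhex-1-en-3-ol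
Conditions: (R)-2-methyl-CBS-oxazaborolidine (10 mol%), BH3·SMe2, THF, −30 °C; MeOH quench
Reagents that add atoms: none
Why: Corey–Bakshi–Shibata reduction, in which the alkenyl group acts as the large substituent so that the (R)-catalyst should deliver hydride to the face giving the (S)-allylic alcohol, the sacrificial C6 centre.

Step 3
Reactants: 5 (3S)-6,6-dimethoxy-2-methylhex-1-en-3-ol; 6 ethyl propiolate
Product: 7 ethyl (2E)-3-{[(3S)-6,6-dimethoxy-2-methylhex-1-en-3-yl]oxy}prop-2-enoate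
Conditions: N-methylmorpholine, CH2Cl2, rt
Reagents that add atoms: none
Why: Amine-mediated oxa-Michael addition of the secondary alcohol to the ynoate should give the (E)-β-alkoxyacrylate without touching C6.

Step 4
Reactants: 7 ethyl (2E)-3-{[(3S)-6,6-dimethoxy-2-methylhex-1-en-3-yl]oxy}prop-2-enoate
Product: 8 ethyl (2E)-3-{[(3S)-2-methyl-6-oxohex-1-en-3-yl]oxy}prop-2-enoate
Conditions: Amberlyst-15, acetone/H2O, rt
Reagents that add atoms: water, O
Why: Acid-catalysed acetal hydrolysis, to which the vinylogous carbonate and the allylic ether should be stable at room temperature.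

Step 5
Reactants: 8 ethyl (2E)-3-{[(3S)-2-methyl-6-oxohex-1-en-3-yl]oxy}prop-2-enoate
Product: 9 ethyl 2-[(2S,3R,6S)-3-hydroxy-6-(prop-1-en-2-yl)oxan-2-yl]acetate
Conditions: SmI2 (3 equiv), MeOH (3 equiv), THF, 0 °C
Reagents that add atoms: none
Why: SmI2 reduces the aldehyde to a samarium ketyl whose carbon (C3) adds to the β-carbon (C2) of the tethered (E)-β-alkoxyacrylate, and a second electron plus methanol turn the α-ester radical into the saturated ester. This is the known ketyl–olefin reductive cyclisation of aldehydes onto β-alkoxyacrylates, widely used for 3-hydroxyoxanes. The oxane (O1, C2–C6) closes in the 6-exo-trig mode. C2 is set by the existing C6 centre, because in the chair transition state the isopropenyl group and the acrylate are both equatorial (2,6-cis), and samarium bridging the ketyl oxygen and the ester carbonyl places the provisional C3 hydroxyl trans to the acetate arm. The step needs the aldehyde to be reduced before the acrylate and cyclisation to outrun pinacol coupling or simple reduction; the easily reduced aldehyde, the activated acceptor five atoms away and the proton source should secure this.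

Step 6
Reactants: 9 ethyl 2-[(2S,3R,6S)-3-hydroxy-6-(prop-1-en-2-yl)oxan-2-yl]acetate
Product: 10 ethyl 2-[(2S,3R,6S)-3-(tert-butyldimethylsilyloxy)-6-(prop-1-en-2-yl)oxan-2-yl]acetate
Conditions: TBSOTf, 2,6-lutidine, CH2Cl2, −78 to 0 °C
Reagents that add atoms: tert-butyldimethylsilyl triflate, CC(C)(C)[Si](C)(C)OS(=O)(=O)C(F)(F)F
Why: Silylation masks the hydroxyl, which would otherwise intercept the carbenoid of step 9 by O–H insertion.

Step 7
Reactants: 10 ethyl 2-[(2S,3R,6S)-3-(tert-butyldimethylsilyloxy)-6-(prop-1-en-2-yl)oxan-2-yl]acetate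
Product: 11 2-[(2S,3R,6S)-3-(tert-butyldimethylsilyloxy)-6-(prop-1-en-2-yl)oxan-2-yl]acetic acid
Conditions: LiOH, THF/H2O, rt; then aq. HCl to pH 3
Reagents that add atoms: lithium hydroxide, [Li+].[OH-]
Why: Saponification of the ethyl ester, to which the secondary silyl ether should be stable.

Step 8
Reactants: 11 2-[(2S,3R,6S)-3-(tert-butyldimethylsilyloxy)-6-(prop-1-en-2-yl)oxan-2-yl]acetic acid
Product: 13 1-diazo-3-[(2S,3R,6S)-3-(tert-butyldimethylsilyloxy)-6-(prop-1-en-2-yl)oxan-2-yl]propan-2-one, via mixed carbonic anhydride 12 (not isolated)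
Conditions: i-BuOCOCl, Et3N, Et2O, 0 °C; then CH2N2, Et2O, 0 °C to rt
Reagents that add atoms: diazomethane, C=[N+]=[N-]
Why: Acylation of diazomethane by the mixed anhydride (first stage of an Arndt–Eistert sequence) gives the α-diazoketone and brings in C9.

Step 9
Reactants: 13 1-diazo-3-[(2S,3R,6S)-3-(tert-butyldimethylsilyloxy)-6-(prop-1-en-2-yl)oxan-2-yl]propan-2-one
Product: 15 (1S,2R,5Z,8S)-2-(tert-butyldimethylsilyloxy)-6-methyl-11-oxabicyclo[6.2.1]undec-5-en-9-one, via oxonium ylide 14 (not isolated)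
Conditions: Cu(hfacac)2 (5 mol%), CH2Cl2, reflux
Reagents that add atoms: none
Why: The copper carbenoid is captured by the ring oxygen O1 to give a five-membered oxonium ylide, whose [2,3]-sigmatropic shift across the C6 isopropenyl unit forms C8–C9, cleaves O1–C6 and enlarges the oxane by three atoms; the bridge forces C9–H cis to C2–H, and the Z-olefin should be the main geometry with this catalyst.

Step 10
Reactants: 15 (1S,2R,5Z,8S)-2-(tert-butyldimethylsilyloxy)-6-methyl-11-oxabicyclo[6.2.1]undec-5-en-9-one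
Product: 16 (1S,2R,5Z,8S)-2-(tert-butyldimethylsilyloxy)-6-methyl-11-oxabicyclo[6.2.1]undeca-5,9-dien-9-yl trifluoromethanesulfonate
Conditions: NaN(SiMe3)2, PhNTf2, THF, −78 °C; aq. NH4Cl
Reagents that add atoms: N-phenylbis(trifluoromethanesulfonimide), O=S(=O)(N(c1ccccc1)S(=O)(=O)C(F)(F)F)C(F)(F)F
Why: Kinetic deprotonation at the C1 methylene (the other α-position is a bridgehead) and O-triflation should give the C10 enol triflate.

Step 11
Reactants: 16 (1S,2R,5Z,8S)-2-(tert-butyldimethylsilyloxy)-6-methyl-11-oxabicyclo[6.2.1]undeca-5,9-dien-9-yl trifluoromethanesulfonate; 17 tributyl(1-ethoxyvinyl)stannane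
Product: 18 (1S,2R,5Z,8S)-2-(tert-butyldimethylsilyloxy)-9-(1-ethoxyethenyl)-6-methyl-11-oxabicyclo[6.2.1]undeca-5,9-diene
Conditions: Pd(PPh3)4 (5 mol%), LiCl, THF, reflux
Reagents that add atoms: none
Why: Stille coupling installs the 1-ethoxyvinyl unit (C11, C12) and gives the electron-rich 2-ethoxydiene.

Step 12
Reactants: 18 (1S,2R,5Z,8S)-2-(tert-butyldimethylsilyloxy)-9-(1-ethoxyethenyl)-6-methyl-11-oxabicyclo[6.2.1]undeca-5,9-diene; 19 methyl vinyl ketone
Product: 21 tricyclic enol ether ketone (1S,2S,3R,6Z,9S,14R): ring A cyclohexene with 11-ethoxy-10(11)-ene and equatorial 14-acetyl fused to the oxonene/tetrahydrofuran bicycle, 3-OTBS, via cycloadduct C14 epimers 20 (not isolated)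
Conditions: toluene, 110 °C; then K2CO3, MeOH, rt
Reagents that add atoms: none
Why: Diels–Alder reaction in which the 2-ethoxydiene directs C12 to the β-carbon of the enone, the dienophile adds to the diene face on the side of the oxygen bridge (setting C1), and carbonate then equilibrates the α-keto centre C14 to the equatorial acetyl cis to H1.

Step 13
Reactants: 21 tricyclic enol ether ketone (1S,2S,3R,6Z,9S,14R)
Product: 22 vinyl triflate of 21 (1S,2S,3R,6Z,9S,14R): C14 carries C(=CH2)OTf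
Conditions: KN(SiMe3)2, PhNTf2, THF, −78 °C; aq. NH4Cl
Reagents that add atoms: N-phenylbis(trifluoromethanesulfonimide), O=S(=O)(N(c1ccccc1)S(=O)(=O)C(F)(F)F)C(F)(F)F
Why: Kinetic enolisation of the methyl ketone at the methyl group, followed by triflation, should give the terminal vinyl triflate.

Step 14
Reactants: 22 vinyl triflate (1S,2S,3R,6Z,9S,14R)
Product: 23 acrylic acid (1S,2S,3R,6Z,9S,14R): C14 carries C(=CH2)CO2H, ring A still the 11-ethoxy enol ether, 3-OTBS
Conditions: Pd(OAc)2 (5 mol%), dppf, CO (1 atm), KOAc, DMF/H2O, 60 °C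
Reagents that add atoms: carbon monoxide, [C-]#[O+]; water, O
Why: Palladium-catalysed hydroxycarbonylation of the vinyl triflate introduces C16 as the carboxylic acid and leaves the former acetyl methyl as the exocyclic methylene C17.

Step 15
Reactants: 23 acrylic acid (1S,2S,3R,6Z,9S,14R)
Product: 24 2-[(1S,2S,3R,6Z,9S,10R,14R)-3-hydroxy-11-oxo-tricycle-14-yl]acrylic acid (C11 ketone, free C3–OH, cis-fused hydroisobenzofuran)
Conditions: 48% aq. HF, MeCN, 0 °C to rt
Reagents that add atoms: water, O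
Why: HF cleaves the silyl ether and hydrolyses the enol ether; C10 is protonated and, being epimerisable α to the C11 ketone, should settle in the cis-fused hydroisobenzofuran.

Step 16
Reactants: 24 hydroxy keto acrylic acid (1S,2S,3R,6Z,9S,10R,14R)
Product: 25 (2R)-2-[(1S,2S,3R,6Z,9S,10R,14R)-3-hydroxy-11-oxo-tricycle-14-yl]propanoic acid (15R)
Conditions: Ru(OAc)2[(R)-BINAP] (2 mol%), H2 (50 atm), MeOH, rt
Reagents that add atoms: none
Why: Carboxylate-directed asymmetric hydrogenation of the 2-substituted acrylic acid should set C15 under catalyst control (ligand sense chosen by analogy with 2-substituted acrylic acids), while the isolated trisubstituted olefin, bishomoallylic to the hydroxyl, and the ketone are not reduced.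

Step 17
Reactants: 25 hydroxy keto acid (1S,2S,3R,6Z,9S,10R,14R,15R)
Product: 26 3,11-diketo acid (1S,2S,6Z,9S,10R,14R,15R)
Conditions: Dess–Martin periodinane, CH2Cl2, rt
Reagents that add atoms: none
Why: Dess–Martin oxidation of the only hydroxyl gives the C3 ketone, and C2, a bridgehead, cannot epimerise.

Step 18
Reactants: 26 3,11-diketo acid (1S,2S,6Z,9S,10R,14R,15R)
Product: 27 3,11-dihydroxy-3,11-dimethyl acid (1S,2S,3S,6Z,9S,10R,11R,14R,15R)
Conditions: MeLi (6 equiv), CeCl3 (6 equiv), THF, −78 °C; aq. NH4Cl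
Reagents that add atoms: methyllithium, [Li]C
Why: Organocerium 1,2-addition to both ketones suppresses enolisation and β-alkoxide elimination; at C3 the methyl should enter from the outer face syn to H2 (the other face is covered by O1, C1 and the C14 side chain), and at C11 axially, anti to the axial C9 substituent on the convex face of ring A.

Step 19
Reactants: 27 dihydroxy acid (1S,2S,3S,6Z,9S,10R,11R,14R,15R)
Product: 29 11-hydroxy lactone (deacetyl target; 1S,2S,3S,6Z,9S,10R,11R,14R,15R), via trichlorobenzoyl mixed anhydride 28 (not isolated)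
Conditions: 2,4,6-Cl3C6H2COCl, Et3N, THF, rt; then DMAP, toluene, 80 °C
Reagents that add atoms: none
Why: Yamaguchi lactonisation, in which the mixed anhydride should acylate the C3 tertiary hydroxyl held next to the side chain and close the seven-membered lactone, whereas the C11 hydroxyl cannot reach the acyl group.

Step 20
Reactants: 29 11-hydroxy lactone
Product: 30 target, 11-acetoxy lactone (1S,2S,3S,6Z,9S,10R,11R,14R,15R)
Conditions: Ac2O, DMAP, Et3N, CH2Cl2, 40 °C
Reagents that add atoms: acetic anhydride, CC(=O)OC(C)=O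
Why: DMAP-catalysed acetylation of the remaining tertiary C11 hydroxyl.

**Compound list**

1 | 4,4-dimethoxybutanenitrile | N#CCCC(OC)OC | starting material
2 | isopropenylmagnesium bromide | CC(=C)[Mg]Br | starting material
3 | bromomagnesium ketimine of 4 | CC(=C)C(CCC(OC)OC)=N[Mg]Br | intermediate
4 | 6,6-dimethoxy-2-methylhex-1-en-3-one | CC(=C)C(=O)CCC(OC)OC | intermediate
5 | (3S)-6,6-dimethoxy-2-methylhex-1-en-3-ol | CC(=C)[C@@H](O)CCC(OC)OC | intermediate
6 | ethyl propiolate | CCOC(=O)C#C | starting material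
7 | ethyl (2E)-3-{[(3S)-6,6-dimethoxy-2-methylhex-1-en-3-yl]oxy}prop-2-enoate | CCOC(=O)/C=C/O[C@@H](CCC(OC)OC)C(C)=C | intermediate
8 | ethyl (2E)-3-{[(3S)-2-methyl-6-oxohex-1-en-3-yl]oxy}prop-2-enoate | CCOC(=O)/C=C/O[C@@H](CCC=O)C(C)=C | intermediate
9 | ethyl 2-[(2S,3R,6S)-3-hydroxy-6-(prop-1-en-2-yl)oxan-2-yl]acetate | CCOC(=O)C[C@@H]1O[C@@H](CC[C@H]1O)C(C)=C | intermediate
10 | ethyl 2-[(2S,3R,6S)-3-(tert-butyldimethylsilyloxy)-6-(prop-1-en-2-yl)oxan-2-yl]acetate | CCOC(=O)C[C@@H]1O[C@@H](CC[C@H]1O[Si](C)(C)C(C)(C)C)C(C)=C | intermediate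
11 | 2-[(2S,3R,6S)-3-(tert-butyldimethylsilyloxy)-6-(prop-1-en-2-yl)oxan-2-yl]acetic acid | OC(=O)C[C@@H]1O[C@@H](CC[C@H]1O[Si](C)(C)C(C)(C)C)C(C)=C | intermediate
12 | isobutyl carbonic mixed anhydride of 11 | CC(C)COC(=O)OC(=O)C[C@@H]1O[C@@H](CC[C@H]1O[Si](C)(C)C(C)(C)C)C(C)=C | intermediate
13 | 1-diazo-3-[(2S,3R,6S)-3-(tert-butyldimethylsilyloxy)-6-(prop-1-en-2-yl)oxan-2-yl]propan-2-one | [N-]=[N+]=CC(=O)C[C@@H]1O[C@@H](CC[C@H]1O[Si](C)(C)C(C)(C)C)C(C)=C | intermediate
14 | bicyclic oxonium ylide (O1 bonded to C2, C6 and carbanionic C9; 3-oxo-oxolanium ring fused to the oxane) | O=C1C[C@H]2[C@H](O[Si](C)(C)C(C)(C)C)CC[C@@H](C(C)=C)[O+]2[CH-]1 | intermediate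
15 | (1S,2R,5Z,8S)-2-(tert-butyldimethylsilyloxy)-6-methyl-11-oxabicyclo[6.2.1]undec-5-en-9-one | O=C1C[C@H]2[C@H](O[Si](C)(C)C(C)(C)C)CC/C=C(C)\C[C@@H]1O2 | intermediate
16 | (1S,2R,5Z,8S)-2-(tert-butyldimethylsilyloxy)-6-methyl-11-oxabicyclo[6.2.1]undeca-5,9-dien-9-yl trifluoromethanesulfonate | FC(F)(F)S(=O)(=O)OC1=C[C@H]2[C@H](O[Si](C)(C)C(C)(C)C)CC/C=C(C)\C[C@@H]1O2 | intermediate
17 | tributyl(1-ethoxyvinyl)stannane | CCCC[Sn](CCCC)(CCCC)C(=C)OCC | starting material
18 | (1S,2R,5Z,8S)-2-(tert-butyldimethylsilyloxy)-9-(1-ethoxyethenyl)-6-methyl-11-oxabicyclo[6.2.1]undeca-5,9-diene | C=C(OCC)C1=C[C@H]2[C@H](O[Si](C)(C)C(C)(C)C)CC/C=C(C)\C[C@@H]1O2 | intermediate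
19 | methyl vinyl ketone (but-3-en-2-one) | CC(=O)C=C | starting material
20 | Diels–Alder adduct, mixture of C14 epimers (1S,2S,3R,6Z,9S) | CCOC1=C2[C@@H]3C/C(C)=C\CC[C@@H](O[Si](C)(C)C(C)(C)C)[C@@H](O3)[C@H]2C(C(C)=O)CC1 | intermediate
21 | tricyclic enol ether ketone, 14-acetyl equatorial (1S,2S,3R,6Z,9S,14R) | CCOC1=C2[C@@H]3C/C(C)=C\CC[C@@H](O[Si](C)(C)C(C)(C)C)[C@@H](O3)[C@H]2[C@H](C(C)=O)CC1 | intermediate
22 | vinyl triflate of 21 (1S,2S,3R,6Z,9S,14R) | CCOC1=C2[C@@H]3C/C(C)=C\CC[C@@H](O[Si](C)(C)C(C)(C)C)[C@@H](O3)[C@H]2[C@H](C(=C)OS(=O)(=O)C(F)(F)F)CC1 | intermediate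
23 | 14-(1-carboxyvinyl) enol ether (1S,2S,3R,6Z,9S,14R) | CCOC1=C2[C@@H]3C/C(C)=C\CC[C@@H](O[Si](C)(C)C(C)(C)C)[C@@H](O3)[C@H]2[C@H](C(=C)C(=O)O)CC1 | intermediate
24 | 3-hydroxy-11-oxo acrylic acid (1S,2S,3R,6Z,9S,10R,14R) | O=C1CC[C@@H](C(=C)C(=O)O)[C@H]2[C@@H]1[C@@H]1C/C(C)=C\CC[C@@H](O)[C@H]2O1 | intermediate
25 | 3-hydroxy-11-oxo propanoic acid (1S,2S,3R,6Z,9S,10R,14R,15R) | O=C1CC[C@@H]([C@@H](C)C(=O)O)[C@H]2[C@@H]1[C@@H]1C/C(C)=C\CC[C@@H](O)[C@H]2O1 | intermediate
26 | 3,11-dioxo propanoic acid (1S,2S,6Z,9S,10R,14R,15R) | O=C1CC[C@@H]([C@@H](C)C(=O)O)[C@H]2[C@@H]1[C@@H]1C/C(C)=C\CCC(=O)[C@H]2O1 | intermediate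
27 | 3,11-dihydroxy-3,11-dimethyl propanoic acid (1S,2S,3S,6Z,9S,10R,11R,14R,15R) | O[C@]1(C)CC[C@@H]([C@@H](C)C(=O)O)[C@H]2[C@@H]1[C@@H]1C/C(C)=C\CC[C@](C)(O)[C@H]2O1 | intermediate
28 | 2,4,6-trichlorobenzoyl mixed anhydride of 27 | O[C@]1(C)CC[C@@H]([C@@H](C)C(=O)OC(=O)c3c(Cl)cc(Cl)cc3Cl)[C@H]2[C@@H]1[C@@H]1C/C(C)=C\CC[C@](C)(O)[C@H]2O1 | intermediate
29 | 11-hydroxy lactone, deacetyl target (1S,2S,3S,6Z,9S,10R,11R,14R,15R) | O[C@]1(C)CC[C@@H]2[C@H]3[C@@H]1[C@@H]1C/C(C)=C\CC[C@](C)(OC(=O)[C@@H]2C)[C@H]3O1 | intermediate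
30 | target, 11-acetoxy lactone (1S,2S,3S,6Z,9S,10R,11R,14R,15R) | CC(=O)O[C@]1(C)CC[C@@H]2[C@H]3[C@@H]1[C@@H]1C/C(C)=C\CC[C@](C)(OC(=O)[C@@H]2C)[C@H]3O1 | target

**Total step count:** 20. **Longest linear sequence:** 20 steps (1 to 30; all other inputs are commercial).

**Steps most likely to fail**

Step 18. What may go wrong: poor facial selectivity at C3 (chelation by O1 would favour the wrong face), or enolisation and β-alkoxide elimination during the double addition. Fallback: C3 is set by the lactone tether instead of by reagent approach. Starting from 25, MeLi/CeCl3 adds only to the C11 ketone and gives the 11-carbinol hydroxy acid F1. Dess–Martin oxidation gives the 3-keto acid F2, and Wittig methylenation (Ph3P=CH2, excess) the 3-methylene acid F3. Iodolactonisation (I2, NaHCO3, MeCN) lets the side-chain carboxylate attack the tertiary terminus C3 from the only face it can reach and gives the iodomethyl lactone F4. Bu3SnH (excess, AIBN, toluene, 80 °C) replaces iodine by hydrogen and the route is rejoined at 29.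

Step 19. What may go wrong: slow acylation of the hindered tertiary hydroxyl and oligomerisation of the activated acid. Fallback: the ring is closed by the alkoxide instead of by carboxyl activation. Starting from 25, the acid is esterified (Me3SiCHN2, MeOH/toluene) to the methyl ester F5 and oxidised (Dess–Martin periodinane) to the diketo ester F6. This is treated with MeLi/CeCl3 at −78 °C; on warming, the C3 alkoxide should attack the neighbouring ester and expel methoxide, which rejoins the route at 29.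

Step 9. What may go wrong: diversion of the carbenoid into C–H insertion next to the silyl ether, and loss of control over olefin geometry. Fallback: a more stabilised, more selective carbenoid. Starting from 11, the acid is homologated (carbonyldiimidazole, then Mg(O2CCH2CO2Et)2, THF) to the β-keto ester F7. Diazo transfer (4-acetamidobenzenesulfonyl azide, Et3N, MeCN) gives the diazo β-keto ester F8. Cu(hfacac)2 in refluxing 1,2-dichloroethane brings about the same ylide formation and [2,3]-shift to the bridged β-keto ester F9. Dealkoxycarbonylation (LiCl, wet DMSO, 140 °C) reprotonates the bridgehead C9 and rejoins the route at 15.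

Further compounds
F1 | step 18 | 11-carbinol hydroxy acid (3-hydroxy-11-hydroxy-11-methyl propanoic acid) | O[C@]1(C)CC[C@@H]([C@@H](C)C(=O)O)[C@H]2[C@@H]1[C@@H]1C/C(C)=C\CC[C@@H](O)[C@H]2O1
F2 | step 18 | 3-keto acid (11-hydroxy-11-methyl-3-oxo propanoic acid) | O[C@]1(C)CC[C@@H]([C@@H](C)C(=O)O)[C@H]2[C@@H]1[C@@H]1C/C(C)=C\CCC(=O)[C@H]2O1
F3 | step 18 | 3-methylene acid | O[C@]1(C)CC[C@@H]([C@@H](C)C(=O)O)[C@H]2[C@@H]1[C@@H]1C/C(C)=C\CCC(=C)[C@H]2O1
F4 | step 18 | iodomethyl lactone (C18 as CH2I) | O[C@]1(C)CC[C@@H]2[C@H]3[C@@H]1[C@@H]1C/C(C)=C\CC[C@](CI)(OC(=O)[C@@H]2C)[C@H]3O1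
F5 | step 19 | methyl ester of 25 | O=C1CC[C@@H]([C@@H](C)C(=O)OC)[C@H]2[C@@H]1[C@@H]1C/C(C)=C\CC[C@@H](O)[C@H]2O1
F6 | step 19 | 3,11-diketo methyl ester | O=C1CC[C@@H]([C@@H](C)C(=O)OC)[C@H]2[C@@H]1[C@@H]1C/C(C)=C\CCC(=O)[C@H]2O1
F7 | step 9 | ethyl 3-oxo-4-[(2S,3R,6S)-3-(tert-butyldimethylsilyloxy)-6-(prop-1-en-2-yl)oxan-2-yl]butanoate | CCOC(=O)CC(=O)C[C@@H]1O[C@@H](CC[C@H]1O[Si](C)(C)C(C)(C)C)C(C)=C
F8 | step 9 | ethyl 2-diazo-3-oxo-4-[(2S,3R,6S)-3-(tert-butyldimethylsilyloxy)-6-(prop-1-en-2-yl)oxan-2-yl]butanoate | CCOC(=O)C(=[N+]=[N-])C(=O)C[C@@H]1O[C@@H](CC[C@H]1O[Si](C)(C)C(C)(C)C)C(C)=C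
F9 | step 9 | bridged β-keto ester (15 with CO2Et on the bridgehead C9) | O=C1C[C@H]2[C@H](O[Si](C)(C)C(C)(C)C)CC/C=C(C)\C[C@]1(C(=O)OCC)O2
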